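The cyclohexane ring is numbered C1 (side-chain carbon), C2 (2-methylbutanoate), C3 (carbinol), C4 and C5 (methyl-bearing and H-bearing epoxide carbons), C6 (CH2). The C3 carbinol and the C4–C5 epoxide are read as a 2-methylcyclohex-2-enone, disconnected at C3–C4 and C5–C6 into a cyclobutanone and a propyne unit. The key step is a nickel-catalysed insertion of 1-(trimethylsilyl)propyne into the C3–C6 bond of a cis-fused 2-oxabicyclo[3.2.0]heptan-7-one. It forms both bonds at once with release of ring strain and carries C1 and C2 through unchanged. The cyclobutanone comes from an intramolecular alkoxyketene–alkene [2+2] cycloaddition of an iridium-derived anti-diol.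

Key step: step 5

Remark: side-chain locants used below are C7 (alkene carbon on C1), C14 (=CH2), C8 (angelate carbinol), C9 to C11 (CH2, epoxide CH, CMe2); (R)-2-methylbutanoic acid and angelic acid are taken as purchased; in step 1 (R)-SEGPHOS is assumed to give the (2S,3S)-diol, and its antipode is used should the sense of induction be opposite.

Step 1
Reactants: 1 4-methylpent-3-en-1-ol; 2 4-ethenyl-1,3-dioxolan-2-one
Product: 3 (2S,3S)-2-ethenyl-6-methylhept-5-ene-1,3-diol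
Conditions: [Ir(cod)Cl]2 (2.5 mol %), (R)-SEGPHOS (5 mol %), 4-cyano-3-nitrobenzoic acid (10 mol %), K3PO4 (5 mol %), THF, 90 °C, sealed tube
Reagents that add atoms: none
Why: Iridium-catalysed transfer-hydrogenative carbonyl (hydroxymethyl)allylation from the alcohol oxidation level, in which the carbonate ionises with loss of CO2 to a (hydroxymethyl)allyl–iridium species that adds to the transient aldehyde through a closed chair transition state, so that the anti C7/C8 relationship follows from the chair and the absolute configuration of both centres from the chiral bisphosphine.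

Step 2
Reactants: 3 (2S,3S)-2-ethenyl-6-methylhept-5-ene-1,3-diol; 4 bromoacetic acid
Product: 5 2-{[(2S,3S)-2-ethenyl-3-hydroxy-6-methylhept-5-en-1-yl]oxy}acetic acid
Conditions: NaH (3.2 equiv), THF, 0 °C; 4 (1.0 equiv) added slowly, then rt; acidic work-up
Reagents that add atoms: none
Why: Williamson ether synthesis in which the unhindered primary alkoxide should alkylate sodium bromoacetate much faster than the α-branched secondary alkoxide, with no stereocentre touched.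

Step 3
Reactants: 5 2-{[(2S,3S)-2-ethenyl-3-hydroxy-6-methylhept-5-en-1-yl]oxy}acetic acid
Product: 7 2-{[(2S,3S)-3-(tert-butyldimethylsilyloxy)-2-ethenyl-6-methylhept-5-en-1-yl]oxy}acetic acid, via bis-silylated silyl ester 6 (not isolated)
Conditions: TBSOTf (2.5 equiv), 2,6-lutidine, CH2Cl2, −78 → 0 °C; then K2CO3, MeOH/THF/H2O, rt; citric acid work-up
Reagents that add atoms: tert-butyldimethylsilyl trifluoromethanesulfonate, CC(C)(C)[Si](C)(C)OS(=O)(=O)C(F)(F)F
Why: Silyl triflate protection silylates both the secondary hydroxyl and the acid, and mild carbonate methanolysis then cleaves only the labile silyl ester, leaving the C8 silyl ether.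

Step 4
Reactants: 7 2-{[(2S,3S)-3-(tert-butyldimethylsilyloxy)-2-ethenyl-6-methylhept-5-en-1-yl]oxy}acetic acid
Product: 10 (1R,4S,5S)-4-[(1S)-1-(tert-butyldimethylsilyloxy)-4-methylpent-3-en-1-yl]-2-oxabicyclo[3.2.0]heptan-7-one, via acid chloride 8 (not isolated), via alkoxyketene 9 (not isolated)
Conditions: (COCl)2, DMF (cat.), CH2Cl2, 0 °C → rt, concentrate; then slow addition to Et3N (3 equiv) in toluene, 110 °C, high dilution
Reagents that add atoms: none
Why: Intramolecular ketene–alkene [2+2] cycloaddition of an alkoxyketene, in which the three-atom tether enforces the cis ring fusion and the regiochemistry (ketene carbonyl carbon to the terminal CH2), and the C7 stereocentre should direct the ketene to the alkene face that places the large C8 substituent exo, trans to C6, which sets C1 (S) and C2 (R).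

Step 5
Reactants: 10 (1R,4S,5S)-4-[(1S)-1-(tert-butyldimethylsilyloxy)-4-methylpent-3-en-1-yl]-2-oxabicyclo[3.2.0]heptan-7-one; 11 trimethyl(prop-1-yn-1-yl)silane
Product: 12 (3S,3aS,7aR)-3-[(1S)-1-(tert-butyldimethylsilyloxy)-4-methylpent-3-en-1-yl]-6-methyl-5-(trimethylsilyl)-3,3a,4,7a-tetrahydro-1-benzofuran-7(2H)-one
Conditions: Ni(cod)2 (10 mol %), PCy3 (20 mol %), 11 (3 equiv), toluene, 100 °C
Reagents that add atoms: none
Why: Nickel-catalysed insertion of an alkyne into a cyclobutanone, a formal [4+2] annulation driven by release of four-membered-ring strain: zerovalent nickel couples the ketone carbonyl of 10 and alkyne 11 oxidatively to an oxanickelacyclopentene (C3–C4 bond), β-carbon elimination then opens the cyclobutane at C3–C6, and reductive elimination from the seven-membered nickelacycle forms C5–C6. The closest known reaction type is the nickel/trialkylphosphine-catalysed intermolecular alkyne insertion into cyclobutanones, azetidin-3-ones and oxetan-3-ones. The cyclohexenone ring is closed by two-carbon ring expansion of the four-membered ring, the last bond (C5–C6) arising by C(sp3)–C(sp2) reductive elimination, and the tetrahydrofuran stays cis-fused. No stereocentre is created, and C1 and C2 are carried over unchanged because no bond to either is broken. The step needs the alkyne orientation with methyl next to the carbonyl, which should follow from the preference of silylalkynes to form the new C–C bond at the carbon remote from silicon, and cleavage of the CH2–C(=O) bond rather than the O–CH–C(=O) bond, which should follow from the preference of β-carbon elimination for the less substituted, unhindered α-carbon.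

Step 6
Reactants: 12 (3S,3aS,7aR)-3-[(1S)-1-(tert-butyldimethylsilyloxy)-4-methylpent-3-en-1-yl]-6-methyl-5-(trimethylsilyl)-3,3a,4,7a-tetrahydro-1-benzofuran-7(2H)-one
Product: 13 (3S,3aS,7S,7aR)-3-[(1S)-1-(tert-butyldimethylsilyloxy)-4-methylpent-3-en-1-yl]-6-methyl-5-(trimethylsilyl)-2,3,3a,4,7,7a-hexahydro-1-benzofuran-7-ol
Conditions: NaBH4, CeCl3·7H2O, MeOH, −78 °C
Reagents that add atoms: none
Why: Luche reduction gives 1,2-reduction of the enone, and hydride should arrive on the convex face of the cis-fused bicycle, anti to the tetrahydrofuran ring, so that the new C3 hydroxyl is cis to the C2 oxygen.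

Step 7
Reactants: 13 (3S,3aS,7S,7aR)-3-[(1S)-1-(tert-butyldimethylsilyloxy)-4-methylpent-3-en-1-yl]-6-methyl-5-(trimethylsilyl)-2,3,3a,4,7,7a-hexahydro-1-benzofuran-7-ol
Product: 14 (3S,3aS,7S,7aR)-3-[(1S)-1-(tert-butyldimethylsilyloxy)-4-methylpent-3-en-1-yl]-6-methyl-7-(triisopropylsilyloxy)-5-(trimethylsilyl)-2,3,3a,4,7,7a-hexahydro-1-benzofuran
Conditions: TIPSOTf, 2,6-lutidine, CH2Cl2, 0 °C → rt
Reagents that add atoms: triisopropylsilyl trifluoromethanesulfonate, CC(C)[Si](C(C)C)(C(C)C)OS(=O)(=O)C(F)(F)F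
Why: Silyl triflate protection masks C3–OH as a silyl ether more robust than the C8 TBS ether, so that it survives the acyl iodide of step 8 and the selective desilylation of step 10.

Step 8
Reactants: 14 (3S,3aS,7S,7aR)-3-[(1S)-1-(tert-butyldimethylsilyloxy)-4-methylpent-3-en-1-yl]-6-methyl-7-(triisopropylsilyloxy)-5-(trimethylsilyl)-2,3,3a,4,7,7a-hexahydro-1-benzofuran; 15 (2R)-2-methylbutanoic acid
Product: 18 (1R,2S,6S)-6-[(2R,3S)-3-(tert-butyldimethylsilyloxy)-1-iodo-6-methylhept-5-en-2-yl]-3-methyl-2-(triisopropylsilyloxy)-4-(trimethylsilyl)cyclohex-3-en-1-yl (2R)-2-methylbutanoate, via (R)-2-methylbutanoyl chloride 16 (not isolated), via (R)-2-methylbutanoyl iodide 17 (not isolated)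
Conditions: 15, (COCl)2, DMF (cat.), CH2Cl2, 0 °C → rt, concentrate; NaI, MeCN, 0 °C; then 14, 0 °C → rt, dark
Reagents that add atoms: sodium iodide, [Na+].[I-]
Why: Acylative cleavage of a cyclic ether by an acyl iodide, in which the ring oxygen (the most basic oxygen present) is acylated to an acyloxonium ion and iodide opens it by SN2 attack at the primary C14 rather than the hindered ring carbon C2, so the C2–O bond and its configuration are kept and the C2 ester of the target is installed in the same step.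

Step 9
Reactants: 18 (1R,2S,6S)-6-[(2R,3S)-3-(tert-butyldimethylsilyloxy)-1-iodo-6-methylhept-5-en-2-yl]-3-methyl-2-(triisopropylsilyloxy)-4-(trimethylsilyl)cyclohex-3-en-1-yl (2R)-2-methylbutanoate
Product: 19 (1R,2S,6S)-6-[(3S)-3-(tert-butyldimethylsilyloxy)-6-methylhepta-1,5-dien-2-yl]-3-methyl-2-(triisopropylsilyloxy)-4-(trimethylsilyl)cyclohex-3-en-1-yl (2R)-2-methylbutanoate
Conditions: DBU (5 equiv), toluene, 90 °C
Reagents that add atoms: none
Why: E2 dehydroiodination with an amidine base, in which the β-branched primary iodide has its only β-hydrogen on C7 and can therefore give only the C7=C14 alkene, and with no ketone in the molecule C2 cannot epimerise.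

Step 10
Reactants: 19 (1R,2S,6S)-6-[(3S)-3-(tert-butyldimethylsilyloxy)-6-methylhepta-1,5-dien-2-yl]-3-methyl-2-(triisopropylsilyloxy)-4-(trimethylsilyl)cyclohex-3-en-1-yl (2R)-2-methylbutanoate
Product: 20 (1R,2S,6S)-6-[(3S)-3-hydroxy-6-methylhepta-1,5-dien-2-yl]-3-methyl-2-(triisopropylsilyloxy)-4-(trimethylsilyl)cyclohex-3-en-1-yl (2R)-2-methylbutanoate
Conditions: HF·pyridine, pyridine, THF, 0 °C
Reagents that add atoms: none
Why: Selective silyl ether cleavage, in which buffered HF·pyridine should remove the secondary TBS ether much faster than the more hindered TIPS ether and leave the ester and the vinylsilane intact.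

Step 11
Reactants: 20 (1R,2S,6S)-6-[(3S)-3-hydroxy-6-methylhepta-1,5-dien-2-yl]-3-methyl-2-(triisopropylsilyloxy)-4-(trimethylsilyl)cyclohex-3-en-1-yl (2R)-2-methylbutanoate; 21 angelic acid, (2Z)-2-methylbut-2-enoic acid
Product: 23 (1R,2S,6S)-3-methyl-6-[(3S)-6-methyl-3-{[(2Z)-2-methylbut-2-enoyl]oxy}hepta-1,5-dien-2-yl]-2-(triisopropylsilyloxy)-4-(trimethylsilyl)cyclohex-3-en-1-yl (2R)-2-methylbutanoate, via angelic 2,4,6-trichlorobenzoic anhydride 22 (not isolated)
Conditions: 21, 2,4,6-trichlorobenzoyl chloride, Et3N, toluene, rt; then 20, 75 °C, no DMAP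
Reagents that add atoms: none
Why: Yamaguchi esterification through the preformed mixed anhydride without DMAP should acylate the hindered allylic alcohol while avoiding base-induced Z to E isomerisation of the angelate to the tiglate.

Step 12
Reactants: 23 (1R,2S,6S)-3-methyl-6-[(3S)-6-methyl-3-{[(2Z)-2-methylbut-2-enoyl]oxy}hepta-1,5-dien-2-yl]-2-(triisopropylsilyloxy)-4-(trimethylsilyl)cyclohex-3-en-1-yl (2R)-2-methylbutanoate
Product: 24 (1R,2S,6S)-2-hydroxy-3-methyl-6-[(3S)-6-methyl-3-{[(2Z)-2-methylbut-2-enoyl]oxy}hepta-1,5-dien-2-yl]-4-(trimethylsilyl)cyclohex-3-en-1-yl (2R)-2-methylbutanoate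
Conditions: HF·pyridine (excess), THF, rt → 40 °C
Reagents that add atoms: none
Why: Fluoride cleavage of the TIPS ether under acidic, non-basic conditions should free C3–OH without acyl migration from the cis C2 ester.

Step 13
Reactants: 24 (1R,2S,6S)-2-hydroxy-3-methyl-6-[(3S)-6-methyl-3-{[(2Z)-2-methylbut-2-enoyl]oxy}hepta-1,5-dien-2-yl]-4-(trimethylsilyl)cyclohex-3-en-1-yl (2R)-2-methylbutanoate
Product: 25 (1R,2R,3R,4S,6R)-2-hydroxy-1-methyl-4-[(3S)-6-methyl-3-{[(2Z)-2-methylbut-2-enoyl]oxy}hepta-1,5-dien-2-yl]-6-(trimethylsilyl)-7-oxabicyclo[4.1.0]heptan-3-yl (2R)-2-methylbutanoate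
Conditions: VO(acac)2 (5 mol %), t-BuOOH (in decane), CH2Cl2, 0 °C → rt
Reagents that add atoms: tert-butyl hydroperoxide, CC(C)(C)OO
Why: Vanadium-catalysed hydroxyl-directed epoxidation delivers the peroxide oxygen from the vanadate ester of C3–OH to the same face of the adjacent C4=C5 bond, which sets C4 and C5 with the epoxide cis to the hydroxyl, while the prenyl, 1,1-disubstituted and angelate alkenes, which are not allylic to a free hydroxyl, should not react.

Step 14
Reactants: 25 (1R,2R,3R,4S,6R)-2-hydroxy-1-methyl-4-[(3S)-6-methyl-3-{[(2Z)-2-methylbut-2-enoyl]oxy}hepta-1,5-dien-2-yl]-6-(trimethylsilyl)-7-oxabicyclo[4.1.0]heptan-3-yl (2R)-2-methylbutanoate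
Product: 26 (1R,2R,3R,4S,6S)-2-hydroxy-1-methyl-4-[(3S)-6-methyl-3-{[(2Z)-2-methylbut-2-enoyl]oxy}hepta-1,5-dien-2-yl]-7-oxabicyclo[4.1.0]heptan-3-yl (2R)-2-methylbutanoate
Conditions: Bu4NF, AcOH (1:1), THF, 0 °C → rt
Reagents that add atoms: none
Why: Fluoride-induced protodesilylation of an α,β-epoxysilane proceeds with retention at the oxirane carbon, acetic acid buffering should suppress acyl migration, and a Payne rearrangement is not possible for the cis epoxy alcohol.

Step 15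
Reactants: 26 (1R,2R,3R,4S,6S)-2-hydroxy-1-methyl-4-[(3S)-6-methyl-3-{[(2Z)-2-methylbut-2-enoyl]oxy}hepta-1,5-dien-2-yl]-7-oxabicyclo[4.1.0]heptan-3-yl (2R)-2-methylbutanoate
Product: 27 (1R,2R,3R,4S,6S)-4-{(3S)-4-[(2R)-3,3-dimethyloxiran-2-yl]-3-{[(2Z)-2-methylbut-2-enoyl]oxy}but-1-en-2-yl}-2-hydroxy-1-methyl-7-oxabicyclo[4.1.0]heptan-3-yl (2R)-2-methylbutanoate
Conditions: D-fructose-derived ketone of the Shi epoxidation (0.3 equiv), Oxone (2KHSO5·KHSO4·K2SO4), K2CO3, Bu4NHSO4, MeCN/dimethoxymethane/aqueous Na2B4O7–Na2EDTA buffer, 0 °C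
Reagents that add atoms: potassium peroxymonosulfate, [K+].[O-]S(=O)(=O)OO
Why: Shi epoxidation, in which the chiral dioxirane should epoxidise the electron-rich trisubstituted prenyl alkene in preference to the 1,1-disubstituted and conjugated alkenes, and the spiro transition state of the D-fructose-derived ketone should deliver oxygen to the face that gives the (R)-epoxide at C10.

Compound list
1 | 4-methylpent-3-en-1-ol | CC(C)=CCCO | starting material
2 | 4-ethenyl-1,3-dioxolan-2-one | C=CC1COC(=O)O1 | starting material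
3 | (2S,3S)-2-ethenyl-6-methylhept-5-ene-1,3-diol | OC[C@H](C=C)[C@@H](O)CC=C(C)C | intermediate
4 | bromoacetic acid | OC(=O)CBr | starting material
5 | 2-{[(2S,3S)-2-ethenyl-3-hydroxy-6-methylhept-5-en-1-yl]oxy}acetic acid | OC(=O)COC[C@H](C=C)[C@@H](O)CC=C(C)C | intermediate
6 | tert-butyldimethylsilyl 2-{[(2S,3S)-3-(tert-butyldimethylsilyloxy)-2-ethenyl-6-methylhept-5-en-1-yl]oxy}acetate | CC(C)(C)[Si](C)(C)OC(=O)COC[C@H](C=C)[C@@H](O[Si](C)(C)C(C)(C)C)CC=C(C)C | intermediate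
7 | 2-{[(2S,3S)-3-(tert-butyldimethylsilyloxy)-2-ethenyl-6-methylhept-5-en-1-yl]oxy}acetic acid | OC(=O)COC[C@H](C=C)[C@@H](O[Si](C)(C)C(C)(C)C)CC=C(C)C | intermediate
8 | 2-{[(2S,3S)-3-(tert-butyldimethylsilyloxy)-2-ethenyl-6-methylhept-5-en-1-yl]oxy}acetyl chloride | ClC(=O)COC[C@H](C=C)[C@@H](O[Si](C)(C)C(C)(C)C)CC=C(C)C | intermediate
9 | 2-{[(2S,3S)-3-(tert-butyldimethylsilyloxy)-2-ethenyl-6-methylhept-5-en-1-yl]oxy}ethen-1-one (alkoxyketene) | O=C=COC[C@H](C=C)[C@@H](O[Si](C)(C)C(C)(C)C)CC=C(C)C | intermediate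
10 | (1R,4S,5S)-4-[(1S)-1-(tert-butyldimethylsilyloxy)-4-methylpent-3-en-1-yl]-2-oxabicyclo[3.2.0]heptan-7-one | O=C1C[C@H]2[C@H]([C@@H](O[Si](C)(C)C(C)(C)C)CC=C(C)C)CO[C@@H]12 | intermediate
11 | trimethyl(prop-1-yn-1-yl)silane | CC#C[Si](C)(C)C | starting material
12 | (3S,3aS,7aR)-3-[(1S)-1-(tert-butyldimethylsilyloxy)-4-methylpent-3-en-1-yl]-6-methyl-5-(trimethylsilyl)-3,3a,4,7a-tetrahydro-1-benzofuran-7(2H)-one | O=C1C(C)=C([Si](C)(C)C)C[C@H]2[C@H]([C@@H](O[Si](C)(C)C(C)(C)C)CC=C(C)C)CO[C@@H]12 | intermediate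
13 | (3S,3aS,7S,7aR)-3-[(1S)-1-(tert-butyldimethylsilyloxy)-4-methylpent-3-en-1-yl]-6-methyl-5-(trimethylsilyl)-2,3,3a,4,7,7a-hexahydro-1-benzofuran-7-ol | O[C@H]1C(C)=C([Si](C)(C)C)C[C@H]2[C@H]([C@@H](O[Si](C)(C)C(C)(C)C)CC=C(C)C)CO[C@@H]12 | intermediate
14 | (3S,3aS,7S,7aR)-3-[(1S)-1-(tert-butyldimethylsilyloxy)-4-methylpent-3-en-1-yl]-6-methyl-7-(triisopropylsilyloxy)-5-(trimethylsilyl)-2,3,3a,4,7,7a-hexahydro-1-benzofuran | CC(C)[Si](C(C)C)(C(C)C)O[C@H]1C(C)=C([Si](C)(C)C)C[C@H]2[C@H]([C@@H](O[Si](C)(C)C(C)(C)C)CC=C(C)C)CO[C@@H]12 | intermediate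
15 | (2R)-2-methylbutanoic acid | CC[C@@H](C)C(=O)O | starting material
16 | (2R)-2-methylbutanoyl chloride | CC[C@@H](C)C(=O)Cl | intermediate
17 | (2R)-2-methylbutanoyl iodide | CC[C@@H](C)C(=O)I | intermediate
18 | (1R,2S,6S)-6-[(2R,3S)-3-(tert-butyldimethylsilyloxy)-1-iodo-6-methylhept-5-en-2-yl]-3-methyl-2-(triisopropylsilyloxy)-4-(trimethylsilyl)cyclohex-3-en-1-yl (2R)-2-methylbutanoate | CC(C)[Si](C(C)C)(C(C)C)O[C@H]1C(C)=C([Si](C)(C)C)C[C@@H]([C@@H](CI)[C@@H](O[Si](C)(C)C(C)(C)C)CC=C(C)C)[C@H]1OC(=O)[C@H](C)CC | intermediate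
19 | (1R,2S,6S)-6-[(3S)-3-(tert-butyldimethylsilyloxy)-6-methylhepta-1,5-dien-2-yl]-3-methyl-2-(triisopropylsilyloxy)-4-(trimethylsilyl)cyclohex-3-en-1-yl (2R)-2-methylbutanoate | CC(C)[Si](C(C)C)(C(C)C)O[C@H]1C(C)=C([Si](C)(C)C)C[C@@H](C(=C)[C@@H](O[Si](C)(C)C(C)(C)C)CC=C(C)C)[C@H]1OC(=O)[C@H](C)CC | intermediate
20 | (1R,2S,6S)-6-[(3S)-3-hydroxy-6-methylhepta-1,5-dien-2-yl]-3-methyl-2-(triisopropylsilyloxy)-4-(trimethylsilyl)cyclohex-3-en-1-yl (2R)-2-methylbutanoate | CC(C)[Si](C(C)C)(C(C)C)O[C@H]1C(C)=C([Si](C)(C)C)C[C@@H](C(=C)[C@@H](O)CC=C(C)C)[C@H]1OC(=O)[C@H](C)CC | intermediate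
21 | angelic acid, (2Z)-2-methylbut-2-enoic acid | C/C=C(/C)C(=O)O | starting material
22 | (2Z)-2-methylbut-2-enoic 2,4,6-trichlorobenzoic anhydride | C/C=C(/C)C(=O)OC(=O)c1c(Cl)cc(Cl)cc1Cl | intermediate
23 | (1R,2S,6S)-3-methyl-6-[(3S)-6-methyl-3-{[(2Z)-2-methylbut-2-enoyl]oxy}hepta-1,5-dien-2-yl]-2-(triisopropylsilyloxy)-4-(trimethylsilyl)cyclohex-3-en-1-yl (2R)-2-methylbutanoate | CC(C)[Si](C(C)C)(C(C)C)O[C@H]1C(C)=C([Si](C)(C)C)C[C@@H](C(=C)[C@@H](OC(=O)/C(C)=C\C)CC=C(C)C)[C@H]1OC(=O)[C@H](C)CC | intermediate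
24 | (1R,2S,6S)-2-hydroxy-3-methyl-6-[(3S)-6-methyl-3-{[(2Z)-2-methylbut-2-enoyl]oxy}hepta-1,5-dien-2-yl]-4-(trimethylsilyl)cyclohex-3-en-1-yl (2R)-2-methylbutanoate | O[C@H]1C(C)=C([Si](C)(C)C)C[C@@H](C(=C)[C@@H](OC(=O)/C(C)=C\C)CC=C(C)C)[C@H]1OC(=O)[C@H](C)CC | intermediate
25 | (1R,2R,3R,4S,6R)-2-hydroxy-1-methyl-4-[(3S)-6-methyl-3-{[(2Z)-2-methylbut-2-enoyl]oxy}hepta-1,5-dien-2-yl]-6-(trimethylsilyl)-7-oxabicyclo[4.1.0]heptan-3-yl (2R)-2-methylbutanoate | O[C@H]1[C@@]2(C)O[C@@]2([Si](C)(C)C)C[C@@H](C(=C)[C@@H](OC(=O)/C(C)=C\C)CC=C(C)C)[C@H]1OC(=O)[C@H](C)CC | intermediate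
26 | (1R,2R,3R,4S,6S)-2-hydroxy-1-methyl-4-[(3S)-6-methyl-3-{[(2Z)-2-methylbut-2-enoyl]oxy}hepta-1,5-dien-2-yl]-7-oxabicyclo[4.1.0]heptan-3-yl (2R)-2-methylbutanoate | O[C@H]1[C@@]2(C)O[C@H]2C[C@@H](C(=C)[C@@H](OC(=O)/C(C)=C\C)CC=C(C)C)[C@H]1OC(=O)[C@H](C)CC | intermediate
27 | (1R,2R,3R,4S,6S)-4-{(3S)-4-[(2R)-3,3-dimethyloxiran-2-yl]-3-{[(2Z)-2-methylbut-2-enoyl]oxy}but-1-en-2-yl}-2-hydroxy-1-methyl-7-oxabicyclo[4.1.0]heptan-3-yl (2R)-2-methylbutanoate | C=C([C@H](C[C@H]1OC1(C)C)OC(=O)/C(C)=C\C)[C@@H]1C[C@@H]2O[C@]2(C)[C@H](O)[C@@H]1OC(=O)[C@H](C)CC | target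

Total step count: 15. Longest linear sequence: 15 steps (1 → 27).

Steps most likely to fail

Step 5. The nickel catalyst may insert the alkyne into the oxygen-bearing C2–C3 bond instead of the C3–C6 bond, or take up the silylalkyne in the reversed orientation. The fallback sets out from 10 and comes back at 26, replacing the insertion by two regiodefined one-carbon homologations. Diazomethane (Et2O/MeOH, 0 °C) should expand 10 with migration of the unsubstituted methylene carbon to the cis-fused cyclopentanone F1. LiN(iPr)2 and Me3SiCl (THF, −78 °C) should give the less substituted trimethylsilyl enol ether F2. Chloro(methyl)carbene (1,1-dichloroethane, n-BuLi, Et2O, −35 °C) should give the siloxycyclopropane F3, which on heating in toluene should open with loss of Me3SiCl to the silicon-free 2-methylcyclohexenone F4. Steps 6 to 12 are then run unchanged on this series: Luche reduction to the allylic alcohol F5, silylation to the TIPS ether F6, acylative ether cleavage to the iodo ester F7, DBU elimination to the diene F8, selective TBS removal to the alcohol F9, Yamaguchi esterification to the angelate F10, and TIPS removal to the allylic alcohol F11. Epoxidation of F11 with VO(acac)2/t-BuOOH gives 26 directly, so step 14 falls away.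

Step 4. The alkoxyketene may dimerise or add only slowly to the unactivated monosubstituted alkene, or add with poor facial selectivity. The fallback sets out from 7 and comes back at 10 through a keteniminium [2+2] cycloaddition. Amide coupling of 7 with pyrrolidine (EDC·HCl, HOBt, CH2Cl2) gives the pyrrolidine amide F12. Tf2O and 2,4,6-collidine (ClCH2CH2Cl, 80 °C) convert it into the keteniminium triflate F13, which should close onto the vinyl group to the cyclobutaniminium triflate F14. Hydrolysis with aqueous NaHCO3 gives 10.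

Step 8. The acyl iodide may also attack the silyl ethers or the prenyl alkene, or acylation of the hindered ring oxygen may be too slow. The fallback sets out from 14 and comes back at 19, separating ring opening from acylation. Me2BBr (Et3N cat., CH2Cl2, 0 °C) should open the tetrahydrofuran by bromide attack at the primary C14 to the bromo alcohol F15. Steglich esterification with 15 (DIC, DMAP cat., CH2Cl2, 0 °C) gives the bromo ester F16. DBU (toluene, 90 °C) eliminates HBr to 19.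

Further compounds
F1 | step 5 | (1R,4S,5S)-4-[(1S)-1-(tert-butyldimethylsilyloxy)-4-methylpent-3-en-1-yl]-2-oxabicyclo[3.3.0]octan-8-one | O=C1CC[C@H]2[C@H]([C@@H](O[Si](C)(C)C(C)(C)C)CC=C(C)C)CO[C@@H]12
F2 | step 5 | trimethylsilyl enol ether of F1 (enol ether double bond towards the ring CH2) | C[Si](C)(C)OC1=CC[C@H]2[C@H]([C@@H](O[Si](C)(C)C(C)(C)C)CC=C(C)C)CO[C@@H]12
F3 | step 5 | chloro(methyl)cyclopropane adduct of F2 (siloxycyclopropane, cyclopropane centres as a mixture) | C[Si](C)(C)OC13C(C)(Cl)C3C[C@H]2[C@H]([C@@H](O[Si](C)(C)C(C)(C)C)CC=C(C)C)CO[C@@H]12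
F4 | step 5 | (3S,3aS,7aR)-3-[(1S)-1-(tert-butyldimethylsilyloxy)-4-methylpent-3-en-1-yl]-6-methyl-3,3a,4,7a-tetrahydro-1-benzofuran-7(2H)-one (12 without the ring trimethylsilyl group) | O=C1C(C)=CC[C@H]2[C@H]([C@@H](O[Si](C)(C)C(C)(C)C)CC=C(C)C)CO[C@@H]12
F5 | step 5 | (3S,3aS,7S,7aR)-3-[(1S)-1-(tert-butyldimethylsilyloxy)-4-methylpent-3-en-1-yl]-6-methyl-2,3,3a,4,7,7a-hexahydro-1-benzofuran-7-ol (13 without the ring trimethylsilyl group) | O[C@H]1C(C)=CC[C@H]2[C@H]([C@@H](O[Si](C)(C)C(C)(C)C)CC=C(C)C)CO[C@@H]12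
F6 | step 5 | 7-O-triisopropylsilyl ether of F5 (14 without the ring trimethylsilyl group) | CC(C)[Si](C(C)C)(C(C)C)O[C@H]1C(C)=CC[C@H]2[C@H]([C@@H](O[Si](C)(C)C(C)(C)C)CC=C(C)C)CO[C@@H]12
F7 | step 5 | (1R,2S,6S)-6-[(2R,3S)-3-(tert-butyldimethylsilyloxy)-1-iodo-6-methylhept-5-en-2-yl]-3-methyl-2-(triisopropylsilyloxy)cyclohex-3-en-1-yl (2R)-2-methylbutanoate | CC(C)[Si](C(C)C)(C(C)C)O[C@H]1C(C)=CC[C@@H]([C@@H](CI)[C@@H](O[Si](C)(C)C(C)(C)C)CC=C(C)C)[C@H]1OC(=O)[C@H](C)CC
F8 | step 5 | (1R,2S,6S)-6-[(3S)-3-(tert-butyldimethylsilyloxy)-6-methylhepta-1,5-dien-2-yl]-3-methyl-2-(triisopropylsilyloxy)cyclohex-3-en-1-yl (2R)-2-methylbutanoate | CC(C)[Si](C(C)C)(C(C)C)O[C@H]1C(C)=CC[C@@H](C(=C)[C@@H](O[Si](C)(C)C(C)(C)C)CC=C(C)C)[C@H]1OC(=O)[C@H](C)CC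
F9 | step 5 | (1R,2S,6S)-6-[(3S)-3-hydroxy-6-methylhepta-1,5-dien-2-yl]-3-methyl-2-(triisopropylsilyloxy)cyclohex-3-en-1-yl (2R)-2-methylbutanoate | CC(C)[Si](C(C)C)(C(C)C)O[C@H]1C(C)=CC[C@@H](C(=C)[C@@H](O)CC=C(C)C)[C@H]1OC(=O)[C@H](C)CC
F10 | step 5 | (1R,2S,6S)-3-methyl-6-[(3S)-6-methyl-3-{[(2Z)-2-methylbut-2-enoyl]oxy}hepta-1,5-dien-2-yl]-2-(triisopropylsilyloxy)cyclohex-3-en-1-yl (2R)-2-methylbutanoate | CC(C)[Si](C(C)C)(C(C)C)O[C@H]1C(C)=CC[C@@H](C(=C)[C@@H](OC(=O)/C(C)=C\C)CC=C(C)C)[C@H]1OC(=O)[C@H](C)CC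
F11 | step 5 | (1R,2S,6S)-2-hydroxy-3-methyl-6-[(3S)-6-methyl-3-{[(2Z)-2-methylbut-2-enoyl]oxy}hepta-1,5-dien-2-yl]cyclohex-3-en-1-yl (2R)-2-methylbutanoate | O[C@H]1C(C)=CC[C@@H](C(=C)[C@@H](OC(=O)/C(C)=C\C)CC=C(C)C)[C@H]1OC(=O)[C@H](C)CC
F12 | step 4 | 2-{[(2S,3S)-3-(tert-butyldimethylsilyloxy)-2-ethenyl-6-methylhept-5-en-1-yl]oxy}-1-(pyrrolidin-1-yl)ethan-1-one | O=C(COC[C@H](C=C)[C@@H](O[Si](C)(C)C(C)(C)C)CC=C(C)C)N1CCCC1
F13 | step 4 | keteniminium triflate derived from F12 | C(OC[C@H](C=C)[C@@H](O[Si](C)(C)C(C)(C)C)CC=C(C)C)=C=[N+]1CCCC1.[O-]S(=O)(=O)C(F)(F)F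
F14 | step 4 | cyclobutaniminium triflate (pyrrolidinium ylidene of 10) | C1CC[N+](C1)=C1C[C@H]2[C@H]([C@@H](O[Si](C)(C)C(C)(C)C)CC=C(C)C)CO[C@@H]12.[O-]S(=O)(=O)C(F)(F)F
F15 | step 8 | (1R,2S,6S)-6-[(2R,3S)-1-bromo-3-(tert-butyldimethylsilyloxy)-6-methylhept-5-en-2-yl]-3-methyl-2-(triisopropylsilyloxy)-4-(trimethylsilyl)cyclohex-3-en-1-ol | CC(C)[Si](C(C)C)(C(C)C)O[C@H]1C(C)=C([Si](C)(C)C)C[C@@H]([C@@H](CBr)[C@@H](O[Si](C)(C)C(C)(C)C)CC=C(C)C)[C@H]1O
F16 | step 8 | (2R)-2-methylbutanoate of F15 (bromo analogue of 18) | CC(C)[Si](C(C)C)(C(C)C)O[C@H]1C(C)=C([Si](C)(C)C)C[C@@H]([C@@H](CBr)[C@@H](O[Si](C)(C)C(C)(C)C)CC=C(C)C)[C@H]1OC(=O)[C@H](C)CC
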